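**Retrosynthetic overview**
- Feature: in ring B (isochromanone numbering) the run C1(=O)–O2–C3–C4 is, atom for atom, a 4-alkyloxetan-2-one. It is held to ring A by the neighbouring carbons C8a (bonded to C1) and C4a (bonded to C4), with the C8 oxygen ortho to C8a, so ring B is a β-lactone with an aryne inserted into its C1–C4 bond.
- Key disconnection: C4–C4a and C1–C8a, leading back to the enolate of the (R)-β-lactone and to 3,5-bis(methoxymethoxy)benzyne from the 1,2-dibromide.
- Ring order: ring A is bought. The four-membered lactone is built next by a catalytic asymmetric ketene–aldehyde (2+2) cycloaddition that sets C3, and it is then enlarged by two atoms to ring B.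
- Aldehyde: (S)-7-silyloxydodecanal comes from (S)-oct-1-yn-3-ol (C6' bought) by silylation, acetylide alkylation with a four-carbon iodoacetal, hydrogenation and hydrolysis.
- Protecting groups: the phenols are MOM ethers and the carbinol a TBS ether, so one dilute-acid treatment ends the route. Methyl ethers are avoided because BBr3 or AlCl3/EtSH, needed for the C6 ether, also turn secondary silyl ethers into halides and can open the lactone at C3.

Key step: step 9

Remark on the chemistry: isochromanone numbering (C1, O2, C3, C4, C4a, C5–C8, C8a) is used for the β-lactone atoms and all key-step intermediates. The (R,R)-triamine ligand of step 6 is assumed to be made beforehand from D-valinol (N-triflylaziridine, then benzylamine) and, as a catalyst component, is not counted.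

**Step 1**
Reactants: 1 (S)-oct-1-yn-3-ol
Product: 2 (S)-tert-butyldimethyl(oct-1-yn-3-yloxy)silane
Conditions: TBSCl, imidazole, DMF, 0 °C → rt
Reagents that add atoms: tert-butyldimethylsilyl chloride (TBSCl), CC(C)(C)[Si](C)(C)Cl
Why: Imidazole-promoted O-silylation of a secondary alcohol leaves the C–O bond untouched, so the bought S centre (later C6') is carried over unchanged.

**Step 2**
Reactants: 3 2-(3-chloropropyl)-1,3-dioxolane
Product: 4 2-(3-iodopropyl)-1,3-dioxolane
Conditions: NaI, acetone, reflux
Reagents that add atoms: sodium iodide, [Na+].[I-]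
Why: Finkelstein halide exchange driven by precipitation of NaCl, carried out because a primary chloride is too slow an electrophile for a lithium acetylide.

**Step 3**
Reactants: 2 (S)-tert-butyldimethyl(oct-1-yn-3-yloxy)silane, 4 2-(3-iodopropyl)-1,3-dioxolane
Product: 6 (S)-tert-butyl{[1-(1,3-dioxolan-2-yl)undec-4-yn-6-yl]oxy}dimethylsilane, via lithium acetylide 5 (not isolated)
Conditions: n-BuLi, THF, −78 °C; then 4, DMPU, −78 °C → rt
Reagents that add atoms: none
Why: SN2 alkylation of a lithium acetylide with a primary iodide in THF/DMPU, in which only the terminal alkyne C–H is deprotonated, so the propargylic stereocentre, silyl ether and acetal are spectators.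

**Step 4**
Reactants: 6 (S)-tert-butyl{[1-(1,3-dioxolan-2-yl)undec-4-yn-6-yl]oxy}dimethylsilane
Product: 7 (S)-tert-butyl{[1-(1,3-dioxolan-2-yl)undecan-6-yl]oxy}dimethylsilane
Conditions: H2 (1 atm), 10% Pd/C, EtOAc, rt
Reagents that add atoms: none
Why: Heterogeneous catalytic hydrogenation of the alkyne to the alkane, run in aprotic EtOAc so that the silyl ether and acetal survive and propargylic C–O hydrogenolysis is held back.

**Step 5**
Reactants: 7 (S)-tert-butyl{[1-(1,3-dioxolan-2-yl)undecan-6-yl]oxy}dimethylsilane
Product: 8 (S)-7-(tert-butyldimethylsilyloxy)dodecanal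
Conditions: PPTS (cat.), acetone/H2O (10:1), reflux
Reagents that add atoms: water, O
Why: Buffered acid hydrolysis of an aldehyde acetal, under which the hindered secondary TBS ether flanked by two alkyl chains hydrolyses far more slowly than the dioxolane.

**Step 6**
Reactants: 8 (S)-7-(tert-butyldimethylsilyloxy)dodecanal, 9 acetyl bromide
Product: 11 (R)-4-[(6S)-6-(tert-butyldimethylsilyloxy)undecyl]oxetan-2-one, via ketene 10 (not isolated)
Conditions: AlMe3 (10 mol %), N-benzyl-N,N-bis[(2R)-3-methyl-2-(trifluoromethylsulfonylamino)butyl]amine (10 mol %), i-Pr2NEt, CH2Cl2, −50 °C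
Reagents that add atoms: none
Why: Catalytic asymmetric acyl halide–aldehyde cyclocondensation (a Lewis-acid-catalysed ketene–aldehyde (2+2) cycloaddition): the amine turns 9 into ketene 10, the chiral trivalent-aluminium bis(sulfonamide) complex binds the unbranched aldehyde and shields one face, and because the L-valinol-derived (S,S) catalyst gives (S)-lactones from unbranched aldehydes, its (R,R) mirror image should send ketene to the Si face of 8 and set C3 as R under pure catalyst control, the remote C6' centre having no influence.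

**Step 7**
Reactants: 12 5-bromobenzene-1,3-diol (5-bromoresorcinol)
Product: 13 1-bromo-3,5-bis(methoxymethoxy)benzene
Conditions: MOMCl, i-Pr2NEt, CH2Cl2, 0 °C → rt
Reagents that add atoms: chloromethyl methyl ether (MOMCl), COCCl
Why: Standard O-alkylation of both phenols with MOMCl and a hindered amine base, giving acetal ethers that are inert to organolithiums and removable with dilute acid.

**Step 8**
Reactants: 13 1-bromo-3,5-bis(methoxymethoxy)benzene
Product: 14 1,2-dibromo-3,5-bis(methoxymethoxy)benzene
Conditions: NBS (1.0 equiv), MeCN, 0 °C → rt, dark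
Reagents that add atoms: N-bromosuccinimide (NBS), O=C1CCC(=O)N1Br
Why: Electrophilic aromatic bromination under acid-free conditions, which should enter at C2 (para to one OMOM, ortho to the other) because the C4 position between the two OMOM groups is sterically shielded.

**Step 9**
Reactants: 11 (R)-4-[(6S)-6-(tert-butyldimethylsilyloxy)undecyl]oxetan-2-one, 14 1,2-dibromo-3,5-bis(methoxymethoxy)benzene
Product: 21 (R)-3-[(6S)-6-(tert-butyldimethylsilyloxy)undecyl]-6,8-bis(methoxymethoxy)isochroman-1-one, via lithium enolate 15 (not isolated), via bromoaryllithium 16 (not isolated), via aryne 17 (not isolated), via aryllithium adduct 18 (not isolated), via benzocyclobutenoxide 19 (not isolated), via lithium dienolate 20 (not isolated)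
Conditions: MesLi (1.0 equiv, from 2-bromomesitylene and n-BuLi), THF, −95 °C; 14 (1.3 equiv); n-BuLi (1.3 equiv, slow addition), −95 → −50 °C; t-BuOH, −78 → 0 °C
Reagents that add atoms: none
Why: Proposed new method: mesityllithium turns 11 into the amine-free enolate 15 (its only by-product, mesitylene, can neither protonate an aryllithium nor add to an aryne), bromine–lithium exchange on 14 gives 16, which loses LiBr to aryne 17, and 15 attacks 17 through C4 at C4a, anti to the C3 side chain, to give aryllithium 18. The C8a carbanion of 18 closes onto the strained lactone carbonyl C1 (4-exo-trig) to the cis-fused benzocyclobutenoxide 19, and oxyanion-driven cleavage of the old C1–C4 bond, directly or after reversible opening to the benzocyclobutenone and its C3 alkoxide, releases both four-membered rings and leaves ring B as dienolate 20, so ring B closes by a two-atom ring expansion and not by cyclisation of an open chain. The closest known reaction types are the acyl-alkylation of arynes by β-keto esters and malonates (C–C σ-bond insertion), the two-carbon ring expansion of cyclic ketone enolates with arynes through benzocyclobutenoxides, and the (2+2) cycloaddition of ketene silyl acetals to 3-alkoxybenzynes; a β-lactone has not served as the σ-bond donor. No stereocentre is created in 21, since C4 ends as CH2 and the transient centres at C4 and C1 vanish, and C3 keeps the R configuration of 11 because none of its bonds is ever broken. The regioselectivity needed (C4 to C4a, C1 to C8a) is secured by the C8 OMOM group, whose inductive pull polarises the aryne so that the nucleophile enters at the distal carbon and the charge develops next to oxygen, as in the known malonate and ketene acetal additions to 3-alkoxybenzynes. The chemoselectivity needed is survival of 15 and 20 against β-elimination: in 15 the C3–O2 bond lies in the nodal plane of the enolate, and 20 is protonated by t-BuOH added at −78 °C before warming, so any 19 still unopened expands in the presence of a proton donor.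

**Step 10**
Reactants: 21 (R)-3-[(6S)-6-(tert-butyldimethylsilyloxy)undecyl]-6,8-bis(methoxymethoxy)isochroman-1-one
Product: 22 (R)-6,8-dihydroxy-3-[(6S)-6-hydroxyundecyl]isochroman-1-one (target)
Conditions: HCl (1.25 M in MeOH), rt → 40 °C
Reagents that add atoms: none
Why: Acid-catalysed acetal exchange removes both aryl MOM ethers and acid methanolysis removes the TBS ether in one operation, while the secondary alcohol, the hydrogen-bonded six-membered lactone and both stereocentres are inert to dilute acid.

**Compound list**
1 | (S)-oct-1-yn-3-ol | CCCCC[C@H](O)C#C | starting material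
2 | (S)-tert-butyldimethyl(oct-1-yn-3-yloxy)silane | CCCCC[C@H](O[Si](C)(C)C(C)(C)C)C#C | intermediate
3 | 2-(3-chloropropyl)-1,3-dioxolane | ClCCCC1OCCO1 | starting material
4 | 2-(3-iodopropyl)-1,3-dioxolane | ICCCC1OCCO1 | intermediate
5 | lithium acetylide of 2, (S)-[3-(tert-butyldimethylsilyloxy)oct-1-yn-1-yl]lithium | CCCCC[C@H](O[Si](C)(C)C(C)(C)C)C#C[Li] | intermediate
6 | (S)-tert-butyl{[1-(1,3-dioxolan-2-yl)undec-4-yn-6-yl]oxy}dimethylsilane | CCCCC[C@H](O[Si](C)(C)C(C)(C)C)C#CCCCC1OCCO1 | intermediate
7 | (S)-tert-butyl{[1-(1,3-dioxolan-2-yl)undecan-6-yl]oxy}dimethylsilane | CCCCC[C@H](O[Si](C)(C)C(C)(C)C)CCCCCC1OCCO1 | intermediate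
8 | (S)-7-(tert-butyldimethylsilyloxy)dodecanal | CCCCC[C@H](O[Si](C)(C)C(C)(C)C)CCCCCC=O | intermediate
9 | acetyl bromide | CC(=O)Br | starting material
10 | ketene | C=C=O | intermediate
11 | (R)-4-[(6S)-6-(tert-butyldimethylsilyloxy)undecyl]oxetan-2-one | CCCCC[C@H](O[Si](C)(C)C(C)(C)C)CCCCC[C@@H]1CC(=O)O1 | intermediate
12 | 5-bromobenzene-1,3-diol | Oc1cc(O)cc(Br)c1 | starting material
13 | 1-bromo-3,5-bis(methoxymethoxy)benzene | COCOc1cc(Br)cc(OCOC)c1 | intermediate
14 | 1,2-dibromo-3,5-bis(methoxymethoxy)benzene | COCOc1cc(OCOC)c(Br)c(Br)c1 | intermediate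
15 | lithium enolate of 11, lithium (R)-2-[(6S)-6-(tert-butyldimethylsilyloxy)undecyl]-2H-oxet-4-olate | CCCCC[C@H](O[Si](C)(C)C(C)(C)C)CCCCC[C@@H]1C=C(O[Li])O1 | intermediate
16 | 6-bromo-2,4-bis(methoxymethoxy)phenyllithium | [Li]c1c(Br)cc(OCOC)cc1OCOC | intermediate
17 | 3,5-bis(methoxymethoxy)benzyne (1,2-didehydro-3,5-bis(methoxymethoxy)benzene) | COCOC1=CC(OCOC)=CC#C1 | intermediate
18 | (3R,4R)-3-[2-lithio-3,5-bis(methoxymethoxy)phenyl]-4-[(6S)-6-(tert-butyldimethylsilyloxy)undecyl]oxetan-2-one (aryl trans to the side chain, Li on C8a) | CCCCC[C@H](O[Si](C)(C)C(C)(C)C)CCCCC[C@H]1OC(=O)[C@@H]1c2cc(OCOC)cc(OCOC)c2[Li] | intermediate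
19 | cis-fused tricyclic lithium alkoxide: benzocyclobutene ring (C4a, C8a, C1, C4) sharing the C1–C4 bond with the oxetane ring (C1, O2, C3, C4), OLi on C1, arene anti to the C3 side chain | CCCCC[C@H](O[Si](C)(C)C(C)(C)C)CCCCC[C@H]1O[C@]2(O[Li])c3c(OCOC)cc(OCOC)cc3[C@H]12 | intermediate
20 | lithium dienolate (C4 anion) of 21, drawn as the o-quinodimethane form with OLi on C1 | CCCCC[C@H](O[Si](C)(C)C(C)(C)C)CCCCC[C@@H]1C=C2C=C(OCOC)C=C(OCOC)C2=C(O[Li])O1 | intermediate
21 | (R)-3-[(6S)-6-(tert-butyldimethylsilyloxy)undecyl]-6,8-bis(methoxymethoxy)isochroman-1-one | CCCCC[C@H](O[Si](C)(C)C(C)(C)C)CCCCC[C@@H]1Cc2cc(OCOC)cc(OCOC)c2C(=O)O1 | intermediate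
22 | (R)-6,8-dihydroxy-3-[(6S)-6-hydroxyundecyl]isochroman-1-one | CCCCC[C@H](O)CCCCC[C@@H]1Cc2cc(O)cc(O)c2C(=O)O1 | target

**Total step count:** 10 steps.
**Longest linear sequence:** 7 steps (1, 3, 4, 5, 6, 9, 10).

**Steps most likely to fail**

**1. Step 9 (key step).**
- The aryl base may add to the lactone carbonyl instead of deprotonating it.
- The enolate may self-acylate while it is being formed.
- The chelated bromoaryllithium may release the aryne only at temperatures the enolate does not survive.
- Proton transfer to the C8a carbanion may stop the sequence at plain α-arylation.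
- The C4 anion may be arylated a second time.
- β-Elimination across C3–C4 may destroy the C3 stereocentre.

The fallback uses known chemistry only. It forms C4–C4a by epoxide opening and C1–C8a by carbonylation, sets out from 8 and 13, and comes back at 21. Corey–Chaykovsky methylenation of 8 (Me3SI, NaH, DMSO/THF) gives 2-[(6S)-6-(tert-butyldimethylsilyloxy)undecyl]oxirane F1 as both epimers at the oxirane carbon. Hydrolytic kinetic resolution with (R,R)-(salen)Co(OAc) and 0.55 equiv of water leaves (R)-2-[(6S)-6-(tert-butyldimethylsilyloxy)undecyl]oxirane F2. Bromine–lithium exchange on 13 (n-BuLi, THF, −78 °C) gives 3,5-bis(methoxymethoxy)phenyllithium F3. This opens F2 at its terminal carbon with BF3·OEt2 at −78 °C to give (2R,8S)-1-[3,5-bis(methoxymethoxy)phenyl]-8-(tert-butyldimethylsilyloxy)tridecan-2-ol F4. NBS in MeCN brominates ortho to the side chain and para to an OMOM group to give (2R,8S)-1-[2-bromo-3,5-bis(methoxymethoxy)phenyl]-8-(tert-butyldimethylsilyloxy)tridecan-2-ol F5. Palladium-catalysed carbonylative lactonisation (Pd(OAc)2, dppf, CO 1 atm, Et3N, DMF, 90 °C) then closes ring B to 21.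

**2. Step 6.** Facial selectivity may be poor, the sense of induction may be opposite to that expected (to be checked by MTPA ester analysis of the hydroxy ester from methanolysis of a sample of 11), or the unbranched aldehyde may self-condense.

The fallback sets C3 by ketone hydrogenation instead of cycloaddition. It sets out from 8 and comes back at 11. Roskamp homologation of 8 (ethyl diazoacetate, SnCl2 cat., CH2Cl2) gives ethyl (S)-9-(tert-butyldimethylsilyloxy)-3-oxotetradecanoate F6. Noyori asymmetric hydrogenation (RuCl2[(R)-BINAP], H2, EtOH) gives ethyl (3R,9S)-9-(tert-butyldimethylsilyloxy)-3-hydroxytetradecanoate F7. Saponification (LiOH, THF/H2O) gives (3R,9S)-9-(tert-butyldimethylsilyloxy)-3-hydroxytetradecanoic acid F8. Lactonisation by carboxyl activation (PhSO2Cl, pyridine, 0 °C) leaves the carbinol C–O bond intact and gives 11 with retention.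

**3. Step 5.** The silyl ether may be lost during the acid cleavage of the dioxolane, or the acetal hydrolysis may stay incomplete at an acidity the silyl ether tolerates.

The fallback reaches the aldehyde by oxidation, with no acid step. It sets out from 2 (through acetylide 5) and comes back at 8. Alkylation of 5 with benzyl 4-bromobutyl ether (THF/DMPU) gives (S)-{[12-(benzyloxy)dodec-7-yn-6-yl]oxy}(tert-butyl)dimethylsilane F9. Hydrogenation over 10% Pd/C in EtOAc saturates the alkyne and cleaves the benzyl ether to give (S)-7-(tert-butyldimethylsilyloxy)dodecan-1-ol F10. Oxidation with TEMPO (cat.) and PhI(OAc)2 in CH2Cl2 gives 8.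

**Further compounds**
F1 | step 9 | 2-[(6S)-6-(tert-butyldimethylsilyloxy)undecyl]oxirane (both epimers at the oxirane carbon) | CCCCC[C@H](O[Si](C)(C)C(C)(C)C)CCCCCC1CO1
F2 | step 9 | (R)-2-[(6S)-6-(tert-butyldimethylsilyloxy)undecyl]oxirane | CCCCC[C@H](O[Si](C)(C)C(C)(C)C)CCCCC[C@@H]1CO1
F3 | step 9 | 3,5-bis(methoxymethoxy)phenyllithium | [Li]c1cc(OCOC)cc(OCOC)c1
F4 | step 9 | (2R,8S)-1-[3,5-bis(methoxymethoxy)phenyl]-8-(tert-butyldimethylsilyloxy)tridecan-2-ol | CCCCC[C@H](O[Si](C)(C)C(C)(C)C)CCCCC[C@@H](O)Cc1cc(OCOC)cc(OCOC)c1
F5 | step 9 | (2R,8S)-1-[2-bromo-3,5-bis(methoxymethoxy)phenyl]-8-(tert-butyldimethylsilyloxy)tridecan-2-ol | CCCCC[C@H](O[Si](C)(C)C(C)(C)C)CCCCC[C@@H](O)Cc1cc(OCOC)cc(OCOC)c1Br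
F6 | step 6 | ethyl (S)-9-(tert-butyldimethylsilyloxy)-3-oxotetradecanoate | CCCCC[C@H](O[Si](C)(C)C(C)(C)C)CCCCCC(=O)CC(=O)OCC
F7 | step 6 | ethyl (3R,9S)-9-(tert-butyldimethylsilyloxy)-3-hydroxytetradecanoate | CCCCC[C@H](O[Si](C)(C)C(C)(C)C)CCCCC[C@@H](O)CC(=O)OCC
F8 | step 6 | (3R,9S)-9-(tert-butyldimethylsilyloxy)-3-hydroxytetradecanoic acid | CCCCC[C@H](O[Si](C)(C)C(C)(C)C)CCCCC[C@@H](O)CC(=O)O
F9 | step 5 | (S)-{[12-(benzyloxy)dodec-7-yn-6-yl]oxy}(tert-butyl)dimethylsilane | CCCCC[C@H](O[Si](C)(C)C(C)(C)C)C#CCCCCOCc1ccccc1
F10 | step 5 | (S)-7-(tert-butyldimethylsilyloxy)dodecan-1-ol | CCCCC[C@H](O[Si](C)(C)C(C)(C)C)CCCCCCO
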